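(The readings come from a simulation with constants of no real substance.)

The south run and its neighbour, the north-east run, differ in one thing: the north-east run holds twice the L.

| flask | Z | X | L | time |
|---|---|---|---|---|
| south | 0.400 M | 0.480 M | 0.00200 M |  |
| north-west | 0.160 M | 0.240 M | 0.00200 M |  |
| north-east | 0.400 M | 0.480 M | 0.00400 M |  |
| north | 0.400 M | 1.40 M | 0.00200 M |  |
| west | 0.400 M | 0.480 M | 0.00920 M | 33 h |

| run | time / h | [J] / M |
|---|---|---|
| south run | 1.3 | 0.072 |
| south run | 2.1 | 0.103 |
| south run | 3.3 | 0.142 |
| south run | 5.2 | 0.174 |
| south run | 8.3 | 0.207 |
| south run | 13 | 0.225 |
| south run | 21 | 0.257 |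
| south run | 33 | 0.283 |
| north-west run | 1.3 | 0.016 |
| north-west run | 2.1 | 0.029 |
| north-west run | 3.3 | 0.036 |
| north-west run | 5.2 | 0.057 |
| north-west run | 8.3 | 0.071 |
| north-west run | 13 | 0.085 |
| north-west run | 21 | 0.100 |
| north-west run | 33 | 0.097 |
| north-east run | 1.3 | 0.112 |
| north-east run | 2.1 | 0.152 |
| north-east run | 3.3 | 0.189 |
| north-east run | 5.2 | 0.212 |
| north-east run | 8.3 | 0.239 |
| north-east run | 13 | 0.255 |
| north-east run | 21 | 0.276 |
| north-east run | 33 | 0.300 |
| north run | 1.3 | 0.160 |
| north run | 2.1 | 0.212 |
| north run | 3.3 | 0.263 |
| north run | 5.2 | 0.299 |
| north run | 8.3 | 0.335 |
| north run | 13 | 0.362 |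
| north run | 21 | 0.383 |
| north run | 33 | 0.393 |

(scatter of a reading: 0.004 M)

* reaction order in [L] at the outset, round the charge of the south run, defined at two percent of the Z turned into J
* reaction order in [X] at the outset, round the charge of the south run, defined at two percent of the Z turned into J
* the north-west run starts with 0.240 M less of Z and of X than the south run, and with no J. Compared where both hold the same amount of Z, once fifteen percent of what the north-west run was charged with has turned into J, is the north-west run faster, slower or alike (within a tenth)?
* J in the west run at 33 h, as a share of the Z charged

- Overall: Z + X -> J, with L as catalyst.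
- Constant volume, constant temperature.
- What is held in complexes is read along with the free species.
- "The second partner" is X.
- An order is taken over about fifteen percent of the charge, up and down.

Two views of these runs are in dispute, and they part over where the flask is heading. The first view, held by the one who made the forecast, is that J forms through L and that the runs slow towards a ceiling, for the south charge near 0.34 M of J. At 33 h the north-east run reads 0.300 M and the south run 0.283 M, a gap of 0.0170 M for the doubled L, so the end looks like something more L does little to lift.

My view is that L fades as J builds up, while Z and X go on reacting without it, by an uncatalysed background route. On that view the end state of the south run is its 0.400 M of Z turned into J, Z being the limiting reagent, with less charged than the 0.480 M of X, and the late climb of J in the south and north-east runs follows the Z and X left and not the L charged.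

So I take the climb of J per hour between 21 h and 33 h and divide it by the product of the Z and X left midway through that climb. The south run gives 0.0794 M⁻¹ h⁻¹ and the north-east run 0.0930 M⁻¹ h⁻¹. The scatter of the readings puts an uncertainty of 0.0173 M⁻¹ h⁻¹ on the south value alone, and the two differ by less than that, although L was doubled. Their mean, 0.0862 M⁻¹ h⁻¹, is a reading that I call the creep constant: on my view, the rate of J that needs no L, per unit of Z times X.

A flask still nearing a ceiling could also climb late, so I carry the creep constant to the outset of the south run, where the order in L is asked. On the south charge the creep constant gives 0.0165 M h⁻¹, while the mean rate up to the first reading, at 1.3 h, is 0.0554 M h⁻¹. That makes the creep a fraction 0.299 of the rate. If the remainder is proportional to L, the order in L is one minus this fraction, 0.701. The mean runs over a slowing stretch, so I expect the order to come out somewhat above this.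

I grant the first view its region. Scaling the L part to the west charge, on the same assumption, cuts the fraction to 0.0848, so the order at the outset of the west run is 0.915, and at that outset a flask carried by L is a fair picture.

The forecast sets the order in L higher than my 0.701. It gives 0.88 for the order in L, 0.92 for the order in X, faster for the north-west run, and 81 % for the west run. Its reading of the slowing is: “The slowdown follows J: product inhibition and/or reversibility.”

The simulation gives an order in L of 0.72, lower than the forecast's, while the order in X is 0.93, the north-west run is faster, and the west run reaches 81.4 %. The south run's rate at two percent of its Z turned is 0.066 M h⁻¹.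

    L + X ⇌ LX, settled at all times (0.2840 M⁻¹)
    LX + Z → J + L (511.2 M⁻¹ h⁻¹)
    L + J → Vo + J (2.052 M⁻¹ h⁻¹)
    Z + X → J (0.1001 M⁻¹ h⁻¹)

At that same amount of Z turned, the north run makes J at 0.17 M h⁻¹. The creep constant, applied to the Z and X left there, gives 0.0470 M h⁻¹, a share of 28.0 %.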